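## The problem

The target **30** is an 18-membered macrocyclic bis(bibenzyl). Four benzene rings are joined in a cycle by two diaryl ether oxygens (ring A–ring B and ring C–ring D) and two CH2CH2 bridges (ring B–ring C and ring A–ring D). There is no stereocentre, so no centre has to be set and none can direct another; the difficulties are regiochemical and entropic (closing the large ring). Ring A is 1,2,3-trisubstituted (C1 methoxy, C2 ether oxygen, C3 bridge carbon), so its oxygen is flanked on both sides and O-arylation of that phenol is the weakest bond construction in a conventional plan. Ring C carries the only free phenol, which must be masked through organolithium, ketene and palladium chemistry. Several intermediates are fragile: an aryl ynol ether and a dimethyl acetal (acid), a cyclobutenone (heat, base) and an electron-rich benzyl bromide. In addition, an aryl chloride must outlast a palladium-catalysed reduction, which fixes the order of events. The enabling feature is ring B: C1' bears the oxygen bonded to ring A C2, C3' bears the ethano arm to ring C, and C5' is hydrogen. With a temporary hydroxyl at C5', ring B is a 3-aryloxy-5-alkylphenol, the pattern that a 3-substituted cyclobutenone and a terminal ynol ether give on heating, so ring B can be grown on the crowded oxygen instead of being attached to it.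

## Retrosynthesis

**Phenol unmasking.** The ring C hydroxyl of **30** is taken back to the benzyl ether **29**. Benzyl survives butyllithium, zinc, ketenes, heat and homogeneous palladium, and it is already present in the commercial ring C building block, so it costs one final hydrogenolysis and no protection step.

**Macrocycle opening at the ring A–ring D bridge.** The bond between ring D and its benzylic CH2 is cut, leading through the alkylborane **28** to the styrene **27**, which carries a chloride on ring D. Cutting either ether instead would bring back the hindered O-arylation, and the ring B–ring C bridge is better made early, inside one fragment. The precursor is an open chain with two mutually inert ends (vinyl and aryl chloride). The forward reaction is a hydroboration followed by an intramolecular B-alkyl Suzuki–Miyaura coupling at high dilution, which needs a ligand able to activate an electron-rich aryl chloride.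

**Adjusting ring A and ring B.** The vinyl group of **27** comes from the aldehyde **26** by methylenation. The aldehyde comes from the acetal triflate **24**, where the C5' oxygen of ring B is removed by formate reduction and the acetal is hydrolysed in the same operation through **25**. Triflate **24** comes from the phenol **23**. Chloride is chosen for ring D because, unlike bromide, it is untouched while the triflate is reduced. The ring A carbon is carried as an acetal and not as a vinyl group, because a styrene would not be safe towards butyllithium or towards the palladium hydride of the reduction.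

**Ring B by benzannulation.** Two ring B bonds of **23** are cut, C2'–C1' (the carbon bearing the temporary hydroxyl) and C3'–C4', giving the ring A ethynyl ether **7** and the cyclobutenone **18**. This removes a whole arene together with the crowded diaryl ether and divides the molecule into a three-step and a six-step fragment. The forward reaction must deliver the aryloxy group meta to both the hydroxyl and the arm, which the polarity of the two partners dictates.

**Ynol ether.** The oxygen–sp carbon bond of **7** is traced to the dichlorovinyl ether **4**, and this through the aldehyde **3** to o-vanillin **1** and trichloroethylene **2**. The phenol oxygen attacks a small, linear electrophile, so the two ortho substituents do not interfere. The acetal is installed after the O-vinylation, because acetals of free salicylaldehydes are labile.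

**Cyclobutenone.** The four-membered ring of **18** is cut to the terminal alkyne **15** and a ketene unit from trichloroacetyl chloride **16**, by way of the dichlorocyclobutenone **17**. Alkyne **15** is cut at its benzylic C–C bond to the benzyl bromide **12** and 1-(trimethylsilyl)propyne **13**, through the silyl alkyne **14**. Bromide **12** goes back through the alcohol **11** to the aldehyde **10**, whose ring C–ring D ether is cut to 4-benzyloxy-3-hydroxybenzaldehyde **8** and 1-chloro-4-iodobenzene **9**. This ether is unhindered and the iodide reacts in preference to the chloride, so a standard copper-catalysed coupling suffices.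

## Roads not taken

Alternative 1: The ring C–ring D ether is cut last. The open-chain bisphenol **A1** (ring C a 2,6-dibromophenol, ring D a 2,6-dichlorophenol) would be oxidised with Tl(NO3)3 in methanol. The ring D oxygen adds to a bromine-bearing ortho carbon of the oxidised ring C, and zinc then restores the arene, giving macrocycle **A2** with a new C–O bond and the 18-membered ring closed.
- Merits: the ring closure is driven by built-in activation, the ring C phenol appears without any protecting group, and one hydrogenolysis of the three carbon–halogen bonds of **A2** would give **30**. In endgame economy this road is better than the chosen one, which needs five steps after ring B is formed.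
- Weak points: **A1** already contains both bridges and the crowded ring A–ring B ether, so the hardest bond still has to be made by arylation of a doubly ortho-substituted phenol. Four halogens must be introduced only to be removed. A stoichiometric trivalent thallium salt is required. The selectivity between the two phenols rests on the dibromophenol being oxidised first.
- Comparison: the chosen plan sets against the shorter finish the fact that the crowded ether is never made by O-arylation and that no toxic oxidant is needed.

Alternative 2: The ring B–ring C bridge is cut at both aryl–carbon bonds. The ring B pinacol boronate **A3**, vinyllithium **A4** and the ring C triflate **A5** would be joined by Pd(OAc)2 and a bisphosphine ligand in a conjunctive coupling: the boronate complex of **A3** and **A4** undergoes a palladium-induced 1,2-shift of the ring B aryl group, giving the benzylic boronate **A6**. No ring is closed.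
- Merits: it is highly convergent, both bridge bonds form in one step from simple partners, and the chloride of **A5** is left alone because the triflate reacts first. In convergence it matches the chosen plan.
- Weak points: boron ends up on a benzylic carbon as a racemic stereocentre that serves no purpose and must be removed by protodeboronation. **A3** already contains the ring A–ring B ether, so the hindered O-arylation is again unsolved. The endgame after **A6** is as long as in the chosen plan.
- Comparison: the chosen plan uses no precious metal to build ring B and obtains the crowded ether as a consequence of ring construction.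

Alternative 3: The macrocycle is cut at the ring B aryl–vinyl bond. The seco acid **A7**, a 2-aryloxybenzoic acid on ring B tethered to a ring C styrene, would be treated with [Cp*RhCl2]2 and Cu(OAc)2. The carboxylate directs trivalent rhodium to the only free ortho C–H bond, and oxidative olefination with the styrene closes the ring as the E-stilbene acid **A8**.
- Merits: the cyclisation needs no halide or boron handle, its regiochemistry is fixed by the single ortho hydrogen, and after protodecarboxylation one hydrogenation would both saturate the alkene and remove the benzyl group to give **30**. That finish is shorter than the one chosen here.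
- Weak points: the reaction type is documented almost entirely for intermolecular cases with activated alkenes. Benzoic acids under these oxidative conditions tend to lactonise onto the new alkene. An E-stilbene in this ring is strained. **A7** still needs the crowded ether and the ring A–ring D bridge made conventionally.
- Comparison: the chosen plan sets a documented thermal, metal-free ring synthesis against the shorter but speculative ring closure.

Key step: step 10

Remark on the chemistry: the target has no stereocentre and the 18-membered ring is assumed to be conformationally mobile, so no axial or planar chirality has to be controlled. Geometry is specified only for the dichlorovinyl ethers and the transient dienylketene.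

## Route

Step 1
Reactants: 1 o-vanillin (2-hydroxy-3-methoxybenzaldehyde); 2 trichloroethylene
Product: 3 2-[(E)-1,2-dichloroethenyloxy]-3-methoxybenzaldehyde
Conditions: K2CO3, DMF, 70 °C
Reagents that add atoms: none
Why: Base-mediated O-vinylation of a phenol with trichloroethylene: K2CO3 eliminates HCl to dichloroacetylene in the flask and the phenoxide adds anti to give the E-1,2-dichlorovinyl ether. The linear electrophile is insensitive to the two ortho substituents, and the non-enolisable aldehyde is a spectator.

Step 2
Reactants: 3 2-[(E)-1,2-dichloroethenyloxy]-3-methoxybenzaldehyde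
Product: 4 2-[(E)-1,2-dichloroethenyloxy]-1-(dimethoxymethyl)-3-methoxybenzene
Conditions: HC(OMe)3, MeOH, p-TsOH (cat.), rt; Et3N quench
Reagents that add atoms: trimethyl orthoformate, COC(OC)OC; methanol, CO
Why: Acid-catalysed acetalisation with the orthoformate as methoxy source and water scavenger. The dichlorovinyl ether is a deactivated enol ether and tolerates catalytic acid at room temperature.

Step 3
Reactants: 4 2-[(E)-1,2-dichloroethenyloxy]-1-(dimethoxymethyl)-3-methoxybenzene
Product: 7 1-(dimethoxymethyl)-2-(ethynyloxy)-3-methoxybenzene (ring A aryl ethynyl ether), via chloroethynyl ether 5 (not isolated), via lithium acetylide 6 (not isolated)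
Conditions: n-BuLi (2.3 equiv), THF, −78 to −40 °C; then H2O, −78 °C; filtration through basic alumina
Reagents that add atoms: none
Why: Standard conversion of a 1,2-dichlorovinyl ether into a terminal ynol ether: elimination of HCl gives the chloroalkyne 5, lithium–chlorine exchange gives the acetylide 6, and protonation gives 7. The acetal is inert to butyllithium at low temperature.

Step 4
Reactants: 8 4-benzyloxy-3-hydroxybenzaldehyde; 9 1-chloro-4-iodobenzene
Product: 10 4-(benzyloxy)-3-(4-chlorophenoxy)benzaldehyde
Conditions: CuI (10 mol %), N,N-dimethylglycine hydrochloride, Cs2CO3, 1,4-dioxane, 90 °C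
Reagents that add atoms: none
Why: Ligand-accelerated Ullmann diaryl ether synthesis. Monovalent copper inserts into the C–I bond far faster than into C–Cl, so the chloride is kept as the later coupling handle, and the aldehyde tolerates the carbonate base.

Step 5
Reactants: 10 4-(benzyloxy)-3-(4-chlorophenoxy)benzaldehyde
Product: 11 [4-(benzyloxy)-3-(4-chlorophenoxy)phenyl]methanol
Conditions: NaBH4, MeOH–THF, 0 °C
Reagents that add atoms: none
Why: Hydride reduction of an aromatic aldehyde; nothing else in the molecule is reducible by NaBH4.

Step 6
Reactants: 11 [4-(benzyloxy)-3-(4-chlorophenoxy)phenyl]methanol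
Product: 12 1-(benzyloxy)-4-(bromomethyl)-2-(4-chlorophenoxy)benzene
Conditions: PBr3, CH2Cl2, 0 °C; used without chromatography
Reagents that add atoms: phosphorus tribromide, BrP(Br)Br
Why: Conversion of a benzylic alcohol into the bromide through its phosphite ester. The para-alkoxy group makes the bromide reactive, so it is carried on directly.

Step 7
Reactants: 12 1-(benzyloxy)-4-(bromomethyl)-2-(4-chlorophenoxy)benzene; 13 1-(trimethylsilyl)propyne
Product: 15 1-(benzyloxy)-4-(but-3-yn-1-yl)-2-(4-chlorophenoxy)benzene, via silyl alkyne 14 (not isolated)
Conditions: 13, n-BuLi, THF, −78 °C; then 12, −78 °C to rt; then Bu4NF, rt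
Reagents that add atoms: none
Why: Alkylation of lithiated 1-(trimethylsilyl)propyne with a benzylic bromide, which occurs at the propargylic carbon because silicon blocks the alkyne terminus. Fluoride then removes the silyl group in the same flask to give the terminal 4-aryl-1-butyne.

Step 8
Reactants: 15 1-(benzyloxy)-4-(but-3-yn-1-yl)-2-(4-chlorophenoxy)benzene; 16 trichloroacetyl chloride
Product: 17 3-{2-[4-(benzyloxy)-3-(4-chlorophenoxy)phenyl]ethyl}-4,4-dichlorocyclobut-2-en-1-one
Conditions: Zn(Cu) couple, Et2O–DME, rt
Reagents that add atoms: none
Why: [2+2] cycloaddition of dichloroketene, generated in the flask by zinc dechlorination of 16, with a terminal alkyne. The alkyne terminus bonds to the ketene carbonyl carbon, so the substituent ends at C3. DME ties up the ZnCl2 formed.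

Step 9
Reactants: 17 3-{2-[4-(benzyloxy)-3-(4-chlorophenoxy)phenyl]ethyl}-4,4-dichlorocyclobut-2-en-1-one
Product: 18 3-{2-[4-(benzyloxy)-3-(4-chlorophenoxy)phenyl]ethyl}cyclobut-2-en-1-one
Conditions: Zn dust, TMEDA, AcOH, EtOH, 0 °C to rt
Reagents that add atoms: none
Why: Reductive removal of both chlorines alpha to the ketone by zinc in buffered acetic acid, the standard route from 4,4-dichlorocyclobutenones to cyclobutenones. The aryl chloride and the benzyl ether are not reduced by zinc.

Step 10
Reactants: 7 1-(dimethoxymethyl)-2-(ethynyloxy)-3-methoxybenzene (1.5 equiv); 18 3-{2-[4-(benzyloxy)-3-(4-chlorophenoxy)phenyl]ethyl}cyclobut-2-en-1-one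
Product: 23 3-{2-[4-(benzyloxy)-3-(4-chlorophenoxy)phenyl]ethyl}-5-[2-(dimethoxymethyl)-6-methoxyphenoxy]phenol, via vinylketene 19 (not isolated), via vinylcyclobutenone 20 (not isolated), via dienylketene 21 (not isolated), via cyclohexadienone 22 (not isolated)
Conditions: toluene, 80 °C, then 110 °C, argon
Reagents that add atoms: none
Why: Danheiser benzannulation, the known thermal cascade of cyclobutenones with heteroatom-substituted alkynes, applied here to an aryl ynol ether, a less common partner than alkyl ynol ethers. Heating opens 18 by 4π electrocyclic cleavage of the C1–C4 bond to the vinylketene 19. In a regiospecific [2+2] cycloaddition the nucleophilic terminal carbon of 7 bonds to the electrophilic ketene carbon and the oxygen-bearing carbon to the ketene alpha carbon, giving 20. A second 4π opening gives the E-dienylketene 21, and its thermally allowed disrotatory 6π electrocyclisation closes ring B as 22, which tautomerises to the phenol 23. The selectivity needed is regiochemical: the aryloxy carbon must end meta to both the new hydroxyl and the arm, and this follows from the matched polarisation of ynol ether and ketene. No stereocentre remains, since the one in 20 is lost on ring opening. The crowded ring A oxygen takes no part because it was bonded beforehand to an sp carbon. The excess of 7 limits acylation of the product phenol by 19.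

Step 11
Reactants: 23 3-{2-[4-(benzyloxy)-3-(4-chlorophenoxy)phenyl]ethyl}-5-[2-(dimethoxymethyl)-6-methoxyphenoxy]phenol
Product: 24 3-{2-[4-(benzyloxy)-3-(4-chlorophenoxy)phenyl]ethyl}-5-[2-(dimethoxymethyl)-6-methoxyphenoxy]phenyl trifluoromethanesulfonate
Conditions: PhNTf2, Et3N, DMAP (cat.), CH2Cl2, rt
Reagents that add atoms: N-phenylbis(trifluoromethanesulfonimide), O=S(=O)(N(c1ccccc1)S(=O)(=O)C(F)(F)F)C(F)(F)F
Why: O-sulfonylation of an unhindered phenol. The neutral triflimide reagent avoids the acidic pyridinium salts of the anhydride method and so spares the acetal.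

Step 12
Reactants: 24 3-{2-[4-(benzyloxy)-3-(4-chlorophenoxy)phenyl]ethyl}-5-[2-(dimethoxymethyl)-6-methoxyphenoxy]phenyl trifluoromethanesulfonate
Product: 26 2-(3-{2-[4-(benzyloxy)-3-(4-chlorophenoxy)phenyl]ethyl}phenoxy)-3-methoxybenzaldehyde, via deoxygenated acetal 25 (not isolated)
Conditions: Pd(OAc)2, PPh3, HCO2H, Et3N, DMF, 60 °C; then 1 M HCl, THF, rt
Reagents that add atoms: water, O
Why: Palladium-catalysed formate reduction of an aryl triflate (oxidative addition, formate exchange, loss of CO2, reductive elimination of Ar–H). With PPh3 as ligand the electron-rich aryl chloride and the benzyl ether are not attacked. The aqueous acid of the work-up then hydrolyses the dimethyl acetal.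

Step 13
Reactants: 26 2-(3-{2-[4-(benzyloxy)-3-(4-chlorophenoxy)phenyl]ethyl}phenoxy)-3-methoxybenzaldehyde
Product: 27 1-(benzyloxy)-2-(4-chlorophenoxy)-4-{2-[3-(2-ethenyl-6-methoxyphenoxy)phenyl]ethyl}benzene
Conditions: Ph3PCH3Br, KOtBu, THF, 0 °C to rt
Reagents that add atoms: methyltriphenylphosphonium bromide, C[P+](c1ccccc1)(c1ccccc1)c1ccccc1.[Br-]
Why: Wittig methylenation of an aromatic aldehyde with the unstabilised ylide; no base-sensitive group is present.

Step 14
Reactants: 27 1-(benzyloxy)-2-(4-chlorophenoxy)-4-{2-[3-(2-ethenyl-6-methoxyphenoxy)phenyl]ethyl}benzene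
Product: 29 O-benzyl macrocycle (the target with its ring C hydroxyl as benzyl ether), via alkylborane 28 (not isolated)
Conditions: 9-BBN, THF, 0 °C to rt; then slow addition to Pd(OAc)2, SPhos, aq. K3PO4, THF–DMF, 70 °C, about 2 mM
Reagents that add atoms: none
Why: Anti-Markovnikov hydroboration of the styrene with 9-BBN, followed by intramolecular B-alkyl Suzuki–Miyaura coupling. The electron-rich dialkylbiarylphosphine lets zerovalent palladium insert into the aryl chloride, and slow addition keeps the borane dilute so that closure of the 18-membered ring competes with oligomerisation.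

Step 15
Reactants: 29 O-benzyl macrocycle
Product: 30 CNP0309263.0 (target)
Conditions: H2 (1 atm), Pd/C, EtOAc–MeOH, rt
Reagents that add atoms: none
Why: Hydrogenolysis of the benzyl ether; the diaryl ethers, the methyl ether and the bibenzyl bridges are stable to these conditions.

## Compound list

1 | o-vanillin (2-hydroxy-3-methoxybenzaldehyde) | COc1cccc(C=O)c1O | starting material
2 | trichloroethylene | ClC=C(Cl)Cl | starting material
3 | 2-[(E)-1,2-dichloroethenyloxy]-3-methoxybenzaldehyde | COc1cccc(C=O)c1O/C(Cl)=C\Cl | intermediate
4 | 2-[(E)-1,2-dichloroethenyloxy]-1-(dimethoxymethyl)-3-methoxybenzene | COc1cccc(C(OC)OC)c1O/C(Cl)=C\Cl | intermediate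
5 | 2-(chloroethynyloxy)-1-(dimethoxymethyl)-3-methoxybenzene | COc1cccc(C(OC)OC)c1OC#CCl | intermediate (not isolated)
6 | {[2-(dimethoxymethyl)-6-methoxyphenoxy]ethynyl}lithium | COc1cccc(C(OC)OC)c1OC#C[Li] | intermediate (not isolated)
7 | 1-(dimethoxymethyl)-2-(ethynyloxy)-3-methoxybenzene | COc1cccc(C(OC)OC)c1OC#C | intermediate
8 | 4-benzyloxy-3-hydroxybenzaldehyde | O=Cc1ccc(OCc2ccccc2)c(O)c1 | starting material
9 | 1-chloro-4-iodobenzene | Clc1ccc(I)cc1 | starting material
10 | 4-(benzyloxy)-3-(4-chlorophenoxy)benzaldehyde | O=Cc1ccc(OCc2ccccc2)c(Oc2ccc(Cl)cc2)c1 | intermediate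
11 | [4-(benzyloxy)-3-(4-chlorophenoxy)phenyl]methanol | OCc1ccc(OCc2ccccc2)c(Oc2ccc(Cl)cc2)c1 | intermediate
12 | 1-(benzyloxy)-4-(bromomethyl)-2-(4-chlorophenoxy)benzene | BrCc1ccc(OCc2ccccc2)c(Oc2ccc(Cl)cc2)c1 | intermediate
13 | 1-(trimethylsilyl)propyne | CC#C[Si](C)(C)C | starting material
14 | {4-[4-(benzyloxy)-3-(4-chlorophenoxy)phenyl]but-1-yn-1-yl}trimethylsilane | C[Si](C)(C)C#CCCc1ccc(OCc2ccccc2)c(Oc2ccc(Cl)cc2)c1 | intermediate (not isolated)
15 | 1-(benzyloxy)-4-(but-3-yn-1-yl)-2-(4-chlorophenoxy)benzene | C#CCCc1ccc(OCc2ccccc2)c(Oc2ccc(Cl)cc2)c1 | intermediate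
16 | trichloroacetyl chloride | ClC(=O)C(Cl)(Cl)Cl | starting material
17 | 3-{2-[4-(benzyloxy)-3-(4-chlorophenoxy)phenyl]ethyl}-4,4-dichlorocyclobut-2-en-1-one | O=C1C=C(CCc2ccc(OCc3ccccc3)c(Oc3ccc(Cl)cc3)c2)C1(Cl)Cl | intermediate
18 | 3-{2-[4-(benzyloxy)-3-(4-chlorophenoxy)phenyl]ethyl}cyclobut-2-en-1-one | O=C1C=C(CCc2ccc(OCc3ccccc3)c(Oc3ccc(Cl)cc3)c2)C1 | intermediate
19 | vinylketene: 3-{2-[4-(benzyloxy)-3-(4-chlorophenoxy)phenyl]ethyl}buta-1,3-dien-1-one | O=C=CC(=C)CCc1ccc(OCc2ccccc2)c(Oc2ccc(Cl)cc2)c1 | intermediate (not isolated)
20 | vinylcyclobutenone (racemic): 3-[2-(dimethoxymethyl)-6-methoxyphenoxy]-4-{4-[4-(benzyloxy)-3-(4-chlorophenoxy)phenyl]but-1-en-2-yl}cyclobut-2-en-1-one | O=C1C=C(Oc2c(OC)cccc2C(OC)OC)C1C(=C)CCc1ccc(OCc2ccccc2)c(Oc2ccc(Cl)cc2)c1 | intermediate (not isolated)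
21 | dienylketene: (3E)-3-[2-(dimethoxymethyl)-6-methoxyphenoxy]-5-{2-[4-(benzyloxy)-3-(4-chlorophenoxy)phenyl]ethyl}hexa-1,3,5-trien-1-one | O=C=C/C(Oc1c(OC)cccc1C(OC)OC)=C\C(=C)CCc1ccc(OCc2ccccc2)c(Oc2ccc(Cl)cc2)c1 | intermediate (not isolated)
22 | cyclohexadienone: 3-[2-(dimethoxymethyl)-6-methoxyphenoxy]-5-{2-[4-(benzyloxy)-3-(4-chlorophenoxy)phenyl]ethyl}cyclohexa-2,4-dien-1-one | O=C1C=C(Oc2c(OC)cccc2C(OC)OC)C=C(CCc2ccc(OCc3ccccc3)c(Oc3ccc(Cl)cc3)c2)C1 | intermediate (not isolated)
23 | 3-{2-[4-(benzyloxy)-3-(4-chlorophenoxy)phenyl]ethyl}-5-[2-(dimethoxymethyl)-6-methoxyphenoxy]phenol | COc1cccc(C(OC)OC)c1Oc1cc(O)cc(c1)CCc1ccc(OCc2ccccc2)c(c1)Oc1ccc(Cl)cc1 | intermediate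
24 | 3-{2-[4-(benzyloxy)-3-(4-chlorophenoxy)phenyl]ethyl}-5-[2-(dimethoxymethyl)-6-methoxyphenoxy]phenyl trifluoromethanesulfonate | COc1cccc(C(OC)OC)c1Oc1cc(OS(=O)(=O)C(F)(F)F)cc(c1)CCc1ccc(OCc2ccccc2)c(c1)Oc1ccc(Cl)cc1 | intermediate
25 | 1-(benzyloxy)-2-(4-chlorophenoxy)-4-(2-{3-[2-(dimethoxymethyl)-6-methoxyphenoxy]phenyl}ethyl)benzene | COc1cccc(C(OC)OC)c1Oc1cccc(c1)CCc1ccc(OCc2ccccc2)c(c1)Oc1ccc(Cl)cc1 | intermediate (not isolated)
26 | 2-(3-{2-[4-(benzyloxy)-3-(4-chlorophenoxy)phenyl]ethyl}phenoxy)-3-methoxybenzaldehyde | COc1cccc(C=O)c1Oc1cccc(c1)CCc1ccc(OCc2ccccc2)c(c1)Oc1ccc(Cl)cc1 | intermediate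
27 | 1-(benzyloxy)-2-(4-chlorophenoxy)-4-{2-[3-(2-ethenyl-6-methoxyphenoxy)phenyl]ethyl}benzene | COc1cccc(C=C)c1Oc1cccc(c1)CCc1ccc(OCc2ccccc2)c(c1)Oc1ccc(Cl)cc1 | intermediate
28 | B-alkyl-9-borabicyclo[3.3.1]nonane: 9-{2-[2-(3-{2-[4-(benzyloxy)-3-(4-chlorophenoxy)phenyl]ethyl}phenoxy)-3-methoxyphenyl]ethyl}-9-BBN | COc1cccc(CCB2C3CCCC2CCC3)c1Oc1cccc(c1)CCc1ccc(OCc2ccccc2)c(c1)Oc1ccc(Cl)cc1 | intermediate (not isolated)
29 | O-benzyl macrocycle (18-membered ring, ring C hydroxyl as benzyl ether) | COc1cccc2c1Oc1cccc(c1)CCc1ccc(OCc3ccccc3)c(c1)Oc1ccc(cc1)CC2 | intermediate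
30 | CNP0309263.0 | COc1cccc2c1Oc1cccc(c1)CCc1ccc(O)c(c1)Oc1ccc(cc1)CC2 | target

## Step count and risks

Total: 15 steps. Longest linear sequence: 12 steps (steps 4–15 from **8**); the ring A branch (steps 1–3) joins at step 10.

**Step 10 (key step).** The aryloxy alkyne is less electron-rich than an alkoxy alkyne, so the [2+2] capture of the vinylketene may be slow. Ketene dimerisation, acylation of the product phenol by the ketene, or thermal oligomerisation of the ynol ether could then take over, and traces of acid could open the acetal. The fallback gives up ring construction and makes the ether by SNAr, with the hindered ring A carbon as the electrophile. It sets out from benzyl bromide **12** and returns at aldehyde **26**. Bromide **12** and PPh3 in hot toluene would give the phosphonium bromide F1. Wittig reaction with 3-hydroxybenzaldehyde (K2CO3, 18-crown-6, CH2Cl2, reflux) would give the stilbene phenol F2. Diimide reduction (p-toluenesulfonyl hydrazide, NaOAc, aqueous THF, reflux), which spares the benzyl ether and the chloride, would give the bibenzyl phenol F3. SNAr of its phenoxide on 2-fluoro-3-methoxybenzaldehyde (K2CO3, DMAc, 130 °C), where the ortho formyl group activates the fluoride and the nucleophile is unhindered, would give **26**.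

**Step 14.** Intermolecular coupling may outrun ring closure, or the alkylborane may be lost by protodeboronation while oxidative addition into the electron-rich chloride is slow. The fallback closes the ring by metathesis, setting out from styrene **27** and returning at target **30**. Suzuki–Miyaura vinylation of the chloride with K[CH2=CHBF3] (Pd(OAc)2, SPhos, Cs2CO3, THF–H2O) would give the bis-styrene F4. Ring-closing metathesis with the second-generation Grubbs catalyst (H2IMes)(PCy3)Cl2Ru=CHPh in dilute toluene would give the macrocyclic stilbene F5. Hydrogenation over Pd/C would saturate the alkene and remove the benzyl group in one operation, giving **30**.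

**Step 8.** Dichloroketene may oligomerise faster than it adds to the unactivated alkyne, and the zinc salts may attack the electron-rich benzyl aryl ether. The fallback uses a keteniminium ion in place of the ketene and needs no dechlorination. It sets out from alkyne **15** and returns at cyclobutenone **18**. N,N-dimethylacetamide, Tf2O and 2,4,6-collidine in 1,2-dichloroethane at reflux would give the cyclobuteniminium triflate F6 by [2+2] cycloaddition, and aqueous NaHCO3 would hydrolyse it to **18**.

**Step 3.** The terminal ynol ether may be lost on isolation by hydration to the aryl acetate or by oligomerisation on concentration. The fallback stores it as a silyl derivative, setting out from dichlorovinyl ether **4** and returning at ynol ether **7**. The acetylide **6**, generated as in step 3, would be quenched with i-Pr3SiCl to give the silyl ynol ether F7, which can be chromatographed and kept. Bu4NF in THF at 0 °C just before step 10 would release **7**.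

## Further compounds

F1 | step 10 | [4-(benzyloxy)-3-(4-chlorophenoxy)benzyl]triphenylphosphonium bromide | [Br-].c1ccc(cc1)[P+](Cc1ccc(OCc2ccccc2)c(Oc2ccc(Cl)cc2)c1)(c1ccccc1)c1ccccc1
F2 | step 10 | 3-{2-[4-(benzyloxy)-3-(4-chlorophenoxy)phenyl]ethenyl}phenol (E isomer drawn; the Z isomer would form beside it) | Oc1cccc(/C=C/c2ccc(OCc3ccccc3)c(Oc3ccc(Cl)cc3)c2)c1
F3 | step 10 | 3-{2-[4-(benzyloxy)-3-(4-chlorophenoxy)phenyl]ethyl}phenol | Oc1cccc(CCc2ccc(OCc3ccccc3)c(Oc3ccc(Cl)cc3)c2)c1
F4 | step 14 | 1-(benzyloxy)-2-(4-ethenylphenoxy)-4-{2-[3-(2-ethenyl-6-methoxyphenoxy)phenyl]ethyl}benzene | COc1cccc(C=C)c1Oc1cccc(c1)CCc1ccc(OCc2ccccc2)c(c1)Oc1ccc(C=C)cc1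
F5 | step 14 | O-benzyl macrocyclic stilbene, ring A–ring D bridge as CH=CH (Z isomer drawn) | COc1cccc(/C=C\c2ccc(cc2)Oc2cc(ccc2OCc2ccccc2)CCc2cccc(c2)O3)c13
F6 | step 8 | N-(3-{2-[4-(benzyloxy)-3-(4-chlorophenoxy)phenyl]ethyl}cyclobut-2-en-1-ylidene)-N-methylmethanaminium trifluoromethanesulfonate | C[N+](C)=C1C=C(CCc2ccc(OCc3ccccc3)c(Oc3ccc(Cl)cc3)c2)C1.[O-]S(=O)(=O)C(F)(F)F
F7 | step 3 | {[2-(dimethoxymethyl)-6-methoxyphenoxy]ethynyl}tri(propan-2-yl)silane | COc1cccc(C(OC)OC)c1OC#C[Si](C(C)C)(C(C)C)C(C)C
A1 | alternative 1 | open-chain bisphenol: 2,6-dibromo-4-{2-[3-(2-[2-(3,5-dichloro-4-hydroxyphenyl)ethyl]-6-methoxyphenoxy)phenyl]ethyl}phenol | COc1cccc(CCc2cc(Cl)c(O)c(Cl)c2)c1Oc1cccc(CCc2cc(Br)c(O)c(Br)c2)c1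
A2 | alternative 1 | bromo dichloro macrocycle with free ring C phenol | COc1cccc2c1Oc1cccc(c1)CCc1cc(Br)c(O)c(c1)Oc1c(Cl)cc(cc1Cl)CC2
A3 | alternative 2 | ring B pinacol boronate: 2-{3-[2-(dimethoxymethyl)-6-methoxyphenoxy]phenyl}-4,4,5,5-tetramethyl-1,3,2-dioxaborolane | COc1cccc(C(OC)OC)c1Oc1cccc(c1)B1OC(C)(C)C(C)(C)O1
A4 | alternative 2 | vinyllithium | [Li]C=C
A5 | alternative 2 | ring C triflate: 4-(benzyloxy)-3-(4-chlorophenoxy)phenyl trifluoromethanesulfonate | O=S(=O)(Oc1ccc(OCc2ccccc2)c(Oc2ccc(Cl)cc2)c1)C(F)(F)F
A6 | alternative 2 | benzylic pinacol boronate (racemic) | COc1cccc(C(OC)OC)c1Oc1cccc(c1)C(B1OC(C)(C)C(C)(C)O1)Cc1ccc(OCc2ccccc2)c(c1)Oc1ccc(Cl)cc1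
A7 | alternative 3 | seco acid: 2-[2-(2-{4-[2-(benzyloxy)-5-ethenylphenoxy]phenyl}ethyl)-6-methoxyphenoxy]benzoic acid | COc1cccc(CCc2ccc(Oc3cc(C=C)ccc3OCc3ccccc3)cc2)c1Oc1ccccc1C(=O)O
A8 | alternative 3 | macrocyclic E-stilbene carboxylic acid | COc1cccc2c1Oc1cccc(c1C(=O)O)/C=C/c1ccc(OCc3ccccc3)c(c1)Oc1ccc(cc1)CC2
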